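## Retrosynthetic overview

1. Target 19 ⇐ fluoride/hydroxide unmasking of epoxy cis-β-lactone methyl ester 17; the oxetanone carries the 12,13-syn hydroxy acid as one unit.
2. Oxirane ⇐ chiral-dioxirane epoxidation of the distal (4Z) olefin of dienoate lactone 16.
3. Oxetanone ⇐ alkaloid-catalysed ketene–aldehyde [2+2] on aldehyde 12 (C12–C13 bond, both centres); 12 ⇐ terminal alkene 11.
4. Dienoate 11 ⇐ one-pot propyne carbocupration/ynoate conjugate addition from bromide 5 (C5–C6 and C3–C4 bonds; 4Z and 2E from two syn additions).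
5. Bromide 5 ⇐ methacrolein + butenyl radical by a new aminocatalytic photochemical addition–protonation (C8–C9 bond, C7 centre). Ring order: oxetanone first, oxirane second, oxetanone opened last.

Assumption: the chain is numbered C1 (enoic acid carbon) to C14; read from the SMILES the target is (2E,4S,5R,7S,12S,13R), with C3 and C6 cis on the oxirane and a 12,13-syn hydroxy acid; compounds 1, 2, 6, 7 and 13 and all catalysts are taken as purchasable or literature compounds.

## Route

Step 1
Reactants: 1 methacrolein (2-methylprop-2-enal); 2 potassium (but-3-en-1-yl)trifluoroborate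
Product: 4 (2S)-2-methylhept-6-en-1-ol, via (2S)-2-methylhept-6-enal 3 (not isolated)
Conditions: 1 (3 equiv), N1,N1-diethyl-3,3-dimethylbutane-1,2-diamine·TfOH (20 mol%, the antipode that gives the (2S) product), 9-mesityl-10-methylacridinium tetrafluoroborate (5 mol%), MeCN/H2O 20:1, 450 nm LEDs, −20 °C; then NaBH4, MeOH, −20 to 0 °C
Reagents that add atoms: none
Why: Proposed new method: the excited acridinium oxidises the alkyltrifluoroborate to the but-3-enyl radical, which adds to the CH2 terminus of the catalyst-bound iminium ion of methacrolein faster than to free enal; the acridinyl radical then reduces the enamine radical cation to a catalyst-bound enamine, whose C2 is protonated on one face by the tertiary ammonium arm of the diamine, setting (S)-C7 (whichever diamine antipode proves to deliver this sense is used) before hydrolysis and in situ NaBH4 reduction fix it; the closest known reaction types are amine-catalysed enantioselective photochemical radical conjugate addition to β-substituted enals (β-stereocenter) and primary-amine-catalysed conjugate addition/enantioselective enamine protonation of α-substituted acroleins with two-electron nucleophiles, and their merger on an α-branched enal with an unstabilised alkyl radical has not been shown.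

Step 2
Reactants: 4 (2S)-2-methylhept-6-en-1-ol
Product: 5 (6S)-7-bromo-6-methylhept-1-ene
Conditions: CBr4, PPh3, CH2Cl2, 0 °C
Reagents that add atoms: carbon tetrabromide, BrC(Br)(Br)Br
Why: Appel reaction, SN2 displacement of the alkoxyphosphonium ion at the primary carbon, so the adjacent C7 stereocenter is not touched.

Step 3
Reactants: 5 (6S)-7-bromo-6-methylhept-1-ene; 6 propyne; 7 methyl but-2-ynoate
Product: 11 methyl (2E,4Z,7S)-3,5,7-trimethyldodeca-2,4,11-trienoate, via Grignard reagent 8 (not isolated), via alkenylcopper 9 (not isolated), via thienylcuprate 10 (not isolated)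
Conditions: Mg, Et2O, 35 °C; CuBr·SMe2, Et2O/Me2S, −45 °C; 6 (3 equiv), −25 °C, 3 h; 2-thienyllithium, THF, −60 °C; 7, −78 to −50 °C; aq NH4Cl
Reagents that add atoms: none
Why: Normant carbocupration: the alkylcopper adds syn across propyne with copper on the terminal carbon (C6 and Cu cis, hence 4Z), and the derived thienylcuprate then adds syn to the ynoate (cuprate conjugate addition, alkenyl group and H cis, hence 2E) with retention of the alkenyl geometry, while C7 and the terminal alkene are untouched.

Step 4
Reactants: 11 methyl (2E,4Z,7S)-3,5,7-trimethyldodeca-2,4,11-trienoate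
Product: 12 methyl (2E,4Z,7S)-3,5,7-trimethyl-12-oxododeca-2,4-dienoate
Conditions: PdCl2(PhCN)2 (12 mol%), CuCl2·2H2O (12 mol%), AgNO2 (6 mol%), O2 (1 atm), t-BuOH/MeNO2 15:1, 20 °C
Reagents that add atoms: dioxygen, O=O
Why: Nitrite-modified, aldehyde-selective Wacker oxidation puts oxygen on the terminal carbon of the unbiased monosubstituted alkene, while the trisubstituted, ester-conjugated olefins are not oxidised and no stereocenter is affected.

Step 5
Reactants: 12 methyl (2E,4Z,7S)-3,5,7-trimethyl-12-oxododeca-2,4-dienoate; 13 3-{[tert-butyl(dimethyl)silyl]oxy}propanoic acid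
Product: 16 methyl (2E,4Z,7S)-11-[(2S,3R)-3-({[tert-butyl(dimethyl)silyl]oxy}methyl)-4-oxooxetan-2-yl]-3,5,7-trimethylundeca-2,4-dienoate, via acid chloride 14 (not isolated), via silyloxymethylketene 15 (not isolated)
Conditions: 13, 1-chloro-N,N,2-trimethylprop-1-en-1-amine, CH2Cl2, 0 °C; this solution added over 2 h to 12, O-trimethylsilylquinine (15 mol%), LiClO4 (2 equiv), iPr2NEt (2.5 equiv), CH2Cl2/Et2O 2:1, −78 °C
Reagents that add atoms: none
Why: Alkaloid-catalysed acyl halide–aldehyde cyclocondensation (formal ketene–aldehyde [2+2]): the quinine-bound Z-ammonium enolate of ketene 15 adds to one face of the Li+-activated aldehyde through a closed transition state and lactonises, giving the cis-oxetanone and setting C12 (S) and C13 (R) together under catalyst control, while −78 °C keeps the β-silyloxy enolate from eliminating and the aldehyde from self-condensing.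

Step 6
Reactants: 16 methyl (2E,4Z,7S)-11-[(2S,3R)-3-({[tert-butyl(dimethyl)silyl]oxy}methyl)-4-oxooxetan-2-yl]-3,5,7-trimethylundeca-2,4-dienoate
Product: 17 methyl (2E)-3-[(2S,3R)-3-{(2S)-6-[(2S,3R)-3-({[tert-butyl(dimethyl)silyl]oxy}methyl)-4-oxooxetan-2-yl]-2-methylhexyl}-3-methyloxiran-2-yl]but-2-enoate
Conditions: 1,2:4,5-di-O-isopropylidene-β-L-erythro-2,3-hexodiulo-2,6-pyranose (enantiomer of the fructose-derived Shi ketone, 30 mol%), KHSO5 (as 2KHSO5·KHSO4·K2SO4), K2CO3, Bu4NHSO4, MeCN/CH2(OMe)2/aq Na2B4O7 (pH 10.5), −5 °C, 2 h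
Reagents that add atoms: potassium peroxymonosulfate, [K+].OOS(=O)(=O)[O-]
Why: Shi epoxidation: the chiral dioxirane transfers oxygen stereospecifically (syn) to the electron-richer distal C4=C5 olefin through a spiro transition state with the C4–H in the hindered quadrant of the L-series ketone, giving the (4S,5R) oxirane with C3 and C6 cis, while the ester-conjugated C2=C3 olefin is inert and the hindered oxetanone survives the short cold exposure to pH 10.5.

Step 7
Reactants: 17 methyl (2E)-3-[(2S,3R)-3-{(2S)-6-[(2S,3R)-3-({[tert-butyl(dimethyl)silyl]oxy}methyl)-4-oxooxetan-2-yl]-2-methylhexyl}-3-methyloxiran-2-yl]but-2-enoate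
Product: 19 (2E,4S,5R,7S,12S,13R)-4,5-epoxy-12-hydroxy-13-(hydroxymethyl)-3,5,7-trimethyltetradec-2-enedioic acid (CNP0468463.2), via hydroxymethyl lactone 18 (not isolated)
Conditions: Bu4NF, THF, 0 °C; then LiOH·H2O, THF/MeOH/H2O 2:1:1, 20 °C; cold 0.2 M HCl to pH 4, immediate extraction
Reagents that add atoms: lithium hydroxide, [Li+].[OH-]
Why: Fluoride desilylation, then hydroxide acyl–oxygen cleavage of the β-lactone and saponification of the methyl ester (retention at C12 and C13); the trisubstituted oxirane is inert to base and tolerates brief acidification to pH 4.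

## Compound list

1 | methacrolein (2-methylprop-2-enal) | C=C(C)C=O | starting material
2 | potassium (but-3-en-1-yl)trifluoroborate | [K+].C=CCC[B-](F)(F)F | starting material
3 | (2S)-2-methylhept-6-enal | O=C[C@@H](C)CCCC=C | intermediate
4 | (2S)-2-methylhept-6-en-1-ol | OC[C@@H](C)CCCC=C | intermediate
5 | (6S)-7-bromo-6-methylhept-1-ene | BrC[C@@H](C)CCCC=C | intermediate
6 | propyne | CC#C | starting material
7 | methyl but-2-ynoate | CC#CC(=O)OC | starting material
8 | bromo[(2S)-2-methylhept-6-en-1-yl]magnesium | Br[Mg]C[C@@H](C)CCCC=C | intermediate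
9 | [(1Z,4S)-2,4-dimethylnona-1,8-dien-1-yl]copper | [Cu]/C=C(C)\C[C@@H](C)CCCC=C | intermediate
10 | lithium [(1Z,4S)-2,4-dimethylnona-1,8-dien-1-yl](thiophen-2-yl)cuprate | [Li+].[Cu-](c1cccs1)/C=C(C)\C[C@@H](C)CCCC=C | intermediate
11 | methyl (2E,4Z,7S)-3,5,7-trimethyldodeca-2,4,11-trienoate | COC(=O)/C=C(C)/C=C(C)\C[C@@H](C)CCCC=C | intermediate
12 | methyl (2E,4Z,7S)-3,5,7-trimethyl-12-oxododeca-2,4-dienoate | COC(=O)/C=C(C)/C=C(C)\C[C@@H](C)CCCCC=O | intermediate
13 | 3-{[tert-butyl(dimethyl)silyl]oxy}propanoic acid | CC(C)(C)[Si](C)(C)OCCC(=O)O | starting material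
14 | 3-{[tert-butyl(dimethyl)silyl]oxy}propanoyl chloride | CC(C)(C)[Si](C)(C)OCCC(=O)Cl | intermediate
15 | 3-{[tert-butyl(dimethyl)silyl]oxy}prop-1-en-1-one (silyloxymethylketene) | CC(C)(C)[Si](C)(C)OCC=C=O | intermediate
16 | methyl (2E,4Z,7S)-11-[(2S,3R)-3-({[tert-butyl(dimethyl)silyl]oxy}methyl)-4-oxooxetan-2-yl]-3,5,7-trimethylundeca-2,4-dienoate | COC(=O)/C=C(C)/C=C(C)\C[C@@H](C)CCCC[C@@H]1OC(=O)[C@@H]1CO[Si](C)(C)C(C)(C)C | intermediate
17 | methyl (2E)-3-[(2S,3R)-3-{(2S)-6-[(2S,3R)-3-({[tert-butyl(dimethyl)silyl]oxy}methyl)-4-oxooxetan-2-yl]-2-methylhexyl}-3-methyloxiran-2-yl]but-2-enoate | COC(=O)/C=C(C)/[C@@H]1O[C@]1(C)C[C@@H](C)CCCC[C@@H]2OC(=O)[C@@H]2CO[Si](C)(C)C(C)(C)C | intermediate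
18 | methyl (2E)-3-[(2S,3R)-3-{(2S)-6-[(2S,3R)-3-(hydroxymethyl)-4-oxooxetan-2-yl]-2-methylhexyl}-3-methyloxiran-2-yl]but-2-enoate | COC(=O)/C=C(C)/[C@@H]1O[C@]1(C)C[C@@H](C)CCCC[C@@H]2OC(=O)[C@@H]2CO | intermediate
19 | (2E,4S,5R,7S,12S,13R)-4,5-epoxy-12-hydroxy-13-(hydroxymethyl)-3,5,7-trimethyltetradec-2-enedioic acid | C/C(=C\C(=O)O)[C@@H]1O[C@]1(C)C[C@@H](C)CCCC[C@H](O)[C@@H](CO)C(=O)O | target

## Step count and risk

Total step count: 7. Longest linear sequence: 7 (1/2 → 4 → 5 → 11 → 12 → 16 → 17 → 19).

Steps most likely to fail: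

**Step 1 (the proposed new reaction).** The risks are racemic radical addition to free methacrolein, erosion of the α-stereocenter through enamine re-formation, and interference between the acridinium and the amine. The fallback uses known chemistry, sets out from 1 and 2 and comes back at 4. Without the chiral diamine, the acridinium-photocatalysed Giese addition of 2 to 1 gives racemic 2-methylhept-6-enal F1, which NaBH4 reduces to racemic 2-methylhept-6-en-1-ol F2. Kinetic resolution with Burkholderia cepacia lipase and vinyl acetate in t-BuOMe at 0 °C acetylates the (S)-alcohol preferentially (modest E for this substrate class; run to partial conversion or recycled) to give (2S)-2-methylhept-6-en-1-yl acetate F3. F3 is separated from the unreacted (R)-alcohol and methanolysed (K2CO3, MeOH) to 4. This replaces asymmetric C–C bond formation by racemic synthesis and enzymatic resolution.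

**Step 3 (three-component carbocupration/conjugate addition).** The risks are sluggish addition of the alkenylcuprate to the β-substituted ynoate and loss of 2E geometry through the allenoate. The fallback sets out from 5 (with 6 and 7) and comes back at 11. The same carbocupration of 6 via 8 and 9 is quenched with I2 to give (1Z,4S)-1-iodo-2,4-dimethylnona-1,8-diene F4. Separately, 7 undergoes syn-hydroboration (B2pin2, CuCl/xantphos, NaOt-Bu, MeOH, THF) to give methyl (2Z)-3-(4,4,5,5-tetramethyl-1,3,2-dioxaborolan-2-yl)but-2-enoate F5. Suzuki–Miyaura coupling of F4 with F5 (PdCl2(dppf), K3PO4, THF/H2O, 40 °C) proceeds with retention at both partners and gives 11.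

**Step 5 (ketene–aldehyde cyclocondensation).** The risks are β-elimination of the silyloxy group to acryloyl species, aldehyde self-aldol, and an untested β-silyloxy ketene. The fallback sets out from 12 and 13 and comes back at 16. Acid 13 is esterified with phenol (DCC, DMAP) to phenyl 3-{[tert-butyl(dimethyl)silyl]oxy}propanoate F6. F6 is converted (LiN(iPr)2, Me3SiCl, THF, −78 °C) into its ketene silyl acetal, tert-butyl(dimethyl){[3-phenoxy-3-(trimethylsilyloxy)prop-2-en-1-yl]oxy}silane F7. A syn-selective Mukaiyama aldol of F7 with 12, catalysed by a tartaric-acid-derived chiral acyloxyborane (20 mol%, EtCN, −78 °C; enantiomer chosen for 12S), gives 1-methyl 14-phenyl (2E,4Z,7S,12S,13R)-13-({[tert-butyl(dimethyl)silyl]oxy}methyl)-12-hydroxy-3,5,7-trimethyltetradeca-2,4-dienedioate F8 after mild acid work-up. Deprotonation of F8 (LiN(SiMe3)2, THF, −78 to 20 °C) closes the alkoxide onto the phenyl ester and gives cis-lactone 16.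

## Further compounds

F1 | step 1 | 2-methylhept-6-enal (racemic) | O=CC(C)CCCC=C
F2 | step 1 | 2-methylhept-6-en-1-ol (racemic) | OCC(C)CCCC=C
F3 | step 1 | (2S)-2-methylhept-6-en-1-yl acetate | CC(=O)OC[C@@H](C)CCCC=C
F4 | step 3 | (1Z,4S)-1-iodo-2,4-dimethylnona-1,8-diene | I/C=C(C)\C[C@@H](C)CCCC=C
F5 | step 3 | methyl (2Z)-3-(4,4,5,5-tetramethyl-1,3,2-dioxaborolan-2-yl)but-2-enoate | COC(=O)/C=C(C)/B1OC(C)(C)C(C)(C)O1
F6 | step 5 | phenyl 3-{[tert-butyl(dimethyl)silyl]oxy}propanoate | CC(C)(C)[Si](C)(C)OCCC(=O)Oc1ccccc1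
F7 | step 5 | tert-butyl(dimethyl){[3-phenoxy-3-(trimethylsilyloxy)prop-2-en-1-yl]oxy}silane | CC(C)(C)[Si](C)(C)OCC=C(O[Si](C)(C)C)Oc1ccccc1
F8 | step 5 | 1-methyl 14-phenyl (2E,4Z,7S,12S,13R)-13-({[tert-butyl(dimethyl)silyl]oxy}methyl)-12-hydroxy-3,5,7-trimethyltetradeca-2,4-dienedioate | COC(=O)/C=C(C)/C=C(C)\C[C@@H](C)CCCC[C@H](O)[C@@H](CO[Si](C)(C)C(C)(C)C)C(=O)Oc1ccccc1
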